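Remark on the chemistry: the two ynol ethers 14 and 20 are treated as not purchasable and are made within the route. Atom labels: ring A is C1 (acetyl), C2 (OH), C3 (CH3), C4 (OCH3), C5 (H), C6 (ether O); ring B is C1' (ether O), C2' (OH), C3' (CH3), C4' (OCH3), C5' (acetyl), C6' (OH).

## Analysis of the target

Leprolomin (29) is two acetophenone rings joined by one ether oxygen, with no stereocentre. Ring A is pentasubstituted and ring B is hexasubstituted. The difficulty is regiochemical: six different substituents must be placed around ring B, and oxygens that differ only as OH and OCH3 must be told apart in both rings. The ether oxygen sits between two ortho substituents on ring B and next to one on ring A, so a late metal-mediated C–O coupling is unattractive. Sensitive features are the electron-rich polyphenol rings (air oxidation, over-substitution), the methoxy groups ortho to acetyl (cleaved by chelating Lewis acids) and the enolisable acetyl groups. The C1 acetyl of ring A is ortho to the ether oxygen, so it cannot be present when the carbon on that oxygen is activated as a ketene: (2-acylaryloxy)ketenes add to their own carbonyl group and end as benzofurans. The strategy rests on the C2'–C3'–C4' segment of ring B: a methyl carbon between a hydroxyl carbon and a methoxy carbon is what forms when a ketene carbonyl carbon and the oxygen-bearing carbon of 1-methoxypropyne flank the methyl-bearing alkyne carbon, and C1' can enter as the sp3 α-carbon of an aryloxyketene. A second feature keeps the rest simple: without its acetyl and with the C2 oxygen as a methyl ether, ring A is a 3,5-dimethoxy-4-methylphenoxy group in which C1 and C5 are mirror-related, so the acetyl can be added late without a regiochemical question.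

## Retrosynthetic reasoning

29 to 28. The O–CH3 bond on the C2 oxygen of ring A is cut. Carrying this hydroxyl as a methyl ether makes ring A symmetric in every earlier compound. The forward step must remove only the methyl group that can chelate a boron Lewis acid together with the C1 acetyl oxygen. The C4 methoxy is para to that acetyl, and the C4' methoxy of ring B sits beside a carbonyl already held in a chelate by the C6' oxygen.

28 to 26. The C1–acetyl bond of ring A and the C5'–acetyl bond of ring B are cut together. An acetyl at C1 cannot be carried earlier, because ketene 16 would add to it intramolecularly. C5' is the only open position of ring B, and C1 and C5 of ring A are still equivalent in 26. The forward step must put one acetyl on each ring.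

26 to 25. The O–Si bond on the C6' oxygen is cut. The silyl group comes from the cyclobutenone synthesis and keeps the C6' oxygen distinct from the C4' methoxy; fluoride removes it.

25 to 17 and 20. The bonds C2'–C3', C4'–C5' and C1'–C2' are cut, which opens ring B. This is the one place where a single operation sets the whole ring B pattern from two small, separately made pieces. The forward reaction must open the cyclobutenone, add the alkyne to the ketene in the right orientation and close the six-membered ring.

17 to 6 and 14. Two C–C bonds of the four-membered ring are cut, giving aryloxyketene 16 (from acid 6) and silyl ynol ether 14. The hindered aryl–O–C1' bond is then already present in 6 as an ordinary ether bond to an sp3 carbon.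

6 to 3 and 4, and 3 to 1. The O–CH2 bond is cut (phenol alkylation), then the phenol C–O bond. In 1 only one ring carbon has no ortho substituent, so a sterically controlled C–H borylation followed by oxidation gives 3 directly.

14 to 12 to 10 to 7 and 8. The alkyne is traced back to a 2-bromovinyl silyl ether (two eliminations of HBr), and this to the silyl enol ether of acetaldehyde, obtained from 7 and 8.

20 to 18. The methyl–alkyne bond and the alkyne itself are traced back to the chloroacetal, through acetylide 19.

## Alternatives that were turned down

Alternative 1: Aryne insertion into a ring B aryl acetate. The C6–O bond and the C1–acetyl bond of ring A are cut together. Fluoride would release the C1–C6 aryne from the ortho-silylaryl triflate A2; the phenoxide from the ring B aryl acetate A3 would add at C6 and the C1 aryl anion would take over the acetyl group, giving tri-O-benzyl leprolomin A1. In its favour, the C2 benzyloxy group of the aryne directs the nucleophile to the distal carbon C6 and leaves the anion at C1, so ether and ring A acetyl arrive correctly in one convergent step. On the placement of the ring A acetyl it is stronger than the chosen route, which needs a late acetylation and a selective demethylation. Against it, A3 is the complete hexasubstituted ring B, and its three oxygens would have to be differentiated by stepwise aromatic chemistry with no ring-forming step to set the pattern. Its phenoxide is flanked by two benzyloxy groups and is a poor partner for a short-lived aryne. The aryl anion can be protonated (for example by the enolisable acetyl of A3) before it is acylated. The chosen strategy offers instead a one-step construction of the ring B pattern and an ether bond made by simple alkylation.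

Alternative 2: Ring A by benzannulation with an aryl ethynyl ether. The ring A bonds C4–C5, C1–C6 and C3–C4 are cut. Cyclobutenone A5 would be heated with the ethynyl ether A6 of the ring B phenol to give diaryl ether A4, with a C4 phenol, a C2 silyl ether and no substituent at C1. It uses the same reliable pericyclic cascade under the same neutral conditions, and A5 is simple; on these points it equals the chosen route. Against it, the ring-forming step is spent on the easier ring, which the chosen route obtains in one step from a commercial arene, while the hexasubstituted ring B must again be made classically as A6. The alkyne A6 is an aryl ynol ether and is less nucleophilic toward a ketene than an alkyl ynol ether. A4 still needs acetylation at C1, where C1 and C5 are no longer equivalent and are both flanked by two oxygens, and O-methylation at C4. The chosen strategy removes that regiochemical question by symmetry and builds the hard ring.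

Alternative 3: Ring B by Diels–Alder on an aryloxy ketoester. The bonds C3'–C4' and C5'–C6' are cut. Diene A8, with the ring A aryloxy group on its C2, would add to 4-methoxybut-3-yn-2-one A9 and aromatise by loss of methanol to the ring A 2-O-benzyl ether of leprolomin A7. It is stronger on end-game economy: ring B arrives with its acetyl and both hydroxyls, and ring A can keep its acetyl, so only a debenzylation remains. Against it, A8 is substituted at both termini, so the reactive s-cis conformer is disfavoured. A9 is a push–pull alkyne whose reacting carbon bears a methoxy donor, so it is a weak dienophile and is sensitive to hydrolysis. Making A8 needs double enol silylation in the presence of ring A's own enolisable acetyl and an ether bond between a hindered, chelated phenol and a tertiary α-carbon. The chosen strategy offers stable, separately purified partners and a cascade whose regiochemistry is fixed by ketene polarity.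

Key step: step 8

## Route

Step 1
Reactants: 1 1,3-dimethoxy-2-methylbenzene (2,6-dimethoxytoluene)
Product: 3 3,5-dimethoxy-4-methylphenol, via aryl pinacolboronate 2 (not isolated)
Conditions: HBpin (1.5 equiv), [Ir(OMe)(cod)]2 (1.5 mol%), dtbpy (3 mol%), cyclohexane, 80 °C; evaporate; then Oxone (2KHSO5·KHSO4·K2SO4), acetone–H2O, rt
Reagents that add atoms: potassium peroxymonosulfate (active component of Oxone), [K+].[O-]S(=O)(=O)OO
Why: Iridium-catalysed aromatic C–H borylation is sterically controlled, and in 1 only the carbon para to the methyl group has no ortho substituent, so a single boronate 2 should form. Oxidation of the C–B bond with peroxymonosulfate in the same flask should give phenol 3.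

Step 2
Reactants: 3 3,5-dimethoxy-4-methylphenol; 4 ethyl bromoacetate
Product: 6 2-(3,5-dimethoxy-4-methylphenoxy)acetic acid, via ethyl ester 5 (not isolated)
Conditions: K2CO3, DMF, 50 °C; then 2 M aq. NaOH, rt; aq. HCl
Reagents that add atoms: sodium hydroxide (supplies one carboxyl oxygen), [Na+].[OH-]
Why: Williamson O-alkylation of the only phenol of 3, followed by saponification of ester 5 in the same pot. Ring A has no acetyl group here, so no aldol-type cyclisation onto the new side chain is possible.

Step 3
Reactants: 7 tetrahydrofuran (reactant and solvent); 8 chlorotriisopropylsilane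
Product: 10 (ethenyloxy)triisopropylsilane, via lithium ethenolate 9 (not isolated)
Conditions: n-BuLi (hexanes), 7 as solvent, rt, 16 h; then 8, DMPU, 0 °C to rt
Reagents that add atoms: none
Why: n-BuLi lithiates tetrahydrofuran at C2 and the anion fragments by [3+2] cycloreversion to ethene and the lithium enolate of acetaldehyde 9. The hindered chlorosilane silylates 9 on oxygen.

Step 4
Reactants: 10 (ethenyloxy)triisopropylsilane
Product: 12 [(2-bromoethenyl)oxy]triisopropylsilane (E/Z mixture), via dibromo ether 11 (not isolated)
Conditions: Br2 (1.0 equiv), CH2Cl2, −78 °C; then Et3N (2 equiv), −78 °C to rt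
Reagents that add atoms: bromine, BrBr
Why: Bromine adds to the enol ether to give α-bromo ether 11, and amine-induced loss of HBr through the oxocarbenium ion returns the enol ether as its 2-bromo derivative, the classical bromination–dehydrobromination route to 2-bromovinyl ethers. The bulky triisopropylsilyl group should keep bromide from attacking silicon.

Step 5
Reactants: 12 [(2-bromoethenyl)oxy]triisopropylsilane
Product: 14 (ethynyloxy)triisopropylsilane, via lithium acetylide 13 (not isolated)
Conditions: LiN(i-Pr)2 (2.2 equiv), THF, −78 °C; then sat. aq. NH4Cl, −78 °C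
Reagents that add atoms: none
Why: Dehydrohalogenation of a 2-halovinyl ether, the classical route to ynol ethers: the amide base removes HBr from either isomer of 12 and deprotonates the alkyne. Cold protonation of acetylide 13 releases 14.

Step 6
Reactants: 6 2-(3,5-dimethoxy-4-methylphenoxy)acetic acid; 14 (ethynyloxy)triisopropylsilane
Product: 17 4-(3,5-dimethoxy-4-methylphenoxy)-3-(triisopropylsilyloxy)cyclobut-2-en-1-one (racemic), via acid chloride 15 (not isolated), via aryloxyketene 16 (not isolated)
Conditions: (COCl)2, DMF (cat.), CH2Cl2, 0 °C to rt, evaporate; then slow addition to 14 (1.5 equiv), Et3N (1.5 equiv), CH2Cl2, 0 °C to rt; filter through Et3N-deactivated silica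
Reagents that add atoms: none
Why: Et3N dehydrochlorinates 15 to aryloxyketene 16, which is trapped in a ketene–ynol ether [2+2] cycloaddition. The nucleophilic terminal carbon of 14 bonds to the ketene carbonyl carbon, so the silyloxy carbon ends up next to the aryloxy-bearing sp3 carbon C4. Ring A has no carbonyl group ortho to the ketene-bearing oxygen, so the intramolecular ketene–carbonyl cycloaddition that leads to benzofurans cannot occur.

Step 7
Reactants: 18 2-chloro-1,1-dimethoxyethane
Product: 20 1-methoxyprop-1-yne, via sodium methoxyacetylide 19 (not isolated)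
Conditions: NaNH2 (3 equiv), liquid NH3, −33 °C; then MeI, −33 °C; distil
Reagents that add atoms: iodomethane, CI
Why: Two β-eliminations (methanol, then HCl) and deprotonation convert the chloroacetal into acetylide 19, which is C-methylated in liquid ammonia. This is the standard preparation of 1-alkoxy-1-alkynes.

Step 8
Reactants: 17 4-(3,5-dimethoxy-4-methylphenoxy)-3-(triisopropylsilyloxy)cyclobut-2-en-1-one; 20 1-methoxyprop-1-yne
Product: 25 2-(3,5-dimethoxy-4-methylphenoxy)-5-methoxy-6-methyl-3-(triisopropylsilyloxy)phenol, via vinylketene 21 (not isolated), via alkenylcyclobutenone 22 (not isolated), via dienylketene 23 (not isolated), via cyclohexadienone 24 (not isolated)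
Conditions: 20 (3 equiv), toluene, sealed tube, 80 °C, then 110 °C
Reagents that add atoms: none
Why: Danheiser benzannulation of a cyclobutenone with an alkoxyalkyne, a thermal pericyclic cascade. Conrotatory 4π electrocyclic opening of the C1–C4 bond of 17, with the aryloxy donor rotating outward, gives vinylketene 21. The ketene C=C of 21 adds 20 in a [2+2] cycloaddition in which the nucleophilic, methyl-bearing alkyne carbon attacks the ketene carbonyl carbon; this forms C2'–C3' and C4'–C5' and closes the four-membered ring of 22. 22 reopens to dienylketene 23, whose thermal disrotatory 6π electrocyclisation forms C1'–C2' and closes ring B as cyclohexadienone 24; tautomerisation of the hydrogen on C1' then gives phenol 25. Two selectivities are needed: the orientation of the [2+2] step, which puts the C3' methyl between the C2' hydroxyl and the C4' methoxy, and reaction at the ketene C=C instead of a [4+2] addition across the whole vinylketene, which would place the aryloxy carbon next to the methoxy carbon. Both follow from the polarisation of the partners: the ketene carbonyl carbon is the only strongly electrophilic site of 21, the methyl-bearing carbon of 20 is its only nucleophilic one, and the oxygen-rich diene unit of 21 is electronically mismatched with an electron-rich alkyne. No stereocentre is formed, and the C4 centre of racemic 17 disappears on aromatisation. The conditions are neutral, so the silyl ether and the methyl ethers should be untouched, and ring A carries no carbonyl group that could intercept a ketene.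

Step 9
Reactants: 25 2-(3,5-dimethoxy-4-methylphenoxy)-5-methoxy-6-methyl-3-(triisopropylsilyloxy)phenol
Product: 26 2-(3,5-dimethoxy-4-methylphenoxy)-5-methoxy-4-methylbenzene-1,3-diol
Conditions: Bu4NF (1.1 equiv), AcOH (1.1 equiv), THF, 0 °C, under argon
Reagents that add atoms: none
Why: Fluoride cleaves the aryl O–Si bond. The acetic acid buffer keeps the electron-rich resorcinol from standing as its phenoxide, which would be prone to air oxidation.

Step 10
Reactants: 26 2-(3,5-dimethoxy-4-methylphenoxy)-5-methoxy-4-methylbenzene-1,3-diol
Product: 28 1-[3-(2-acetyl-3,5-dimethoxy-4-methylphenoxy)-2,4-dihydroxy-6-methoxy-5-methylphenyl]ethan-1-one, via aryl acetate 27 (not isolated)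
Conditions: Ac2O (3.2 equiv), BF3·OEt2, 60 °C; aq. NaOAc; then MeOH, HCl (cat.), 50 °C
Reagents that add atoms: acetic anhydride, CC(=O)OC(C)=O
Why: Friedel–Crafts and Fries C-acetylation under BF3: ring B can react only at C5', where the acyl group arrives ortho to the C6' hydroxyl and is held as a boron chelate. Ring A reacts at one of its two symmetry-equivalent positions (ortho to the ether oxygen, para to a methoxy), and the first acetyl then deactivates that ring. Acidic methanolysis removes the O-acetyl group assumed to remain on the non-chelated C2' hydroxyl (27) and breaks the boron chelate.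

Step 11
Reactants: 28 1-[3-(2-acetyl-3,5-dimethoxy-4-methylphenoxy)-2,4-dihydroxy-6-methoxy-5-methylphenyl]ethan-1-one
Product: 29 leprolomin
Conditions: BCl3 (1 M in CH2Cl2, 4 equiv), CH2Cl2, −78 to 0 °C; then H2O–MeOH
Reagents that add atoms: none
Why: Chelation-controlled ether cleavage: BCl3 removes a methyl group only where the methoxy oxygen and an ortho carbonyl oxygen can bind the same boron. In ring A only the C2 methoxy qualifies, since the C4 methoxy is para to the acetyl. In ring B the acetyl oxygen is already held in a chelate with the boron on the C6' oxygen, the situation in which 2-hydroxy-6-methoxyaryl ketones resist a second demethylation at low temperature.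

## Compound list

1 | 1,3-dimethoxy-2-methylbenzene (2,6-dimethoxytoluene) | COc1cccc(OC)c1C | starting material
2 | 2-(3,5-dimethoxy-4-methylphenyl)-4,4,5,5-tetramethyl-1,3,2-dioxaborolane | COc1cc(B2OC(C)(C)C(C)(C)O2)cc(OC)c1C | intermediate
3 | 3,5-dimethoxy-4-methylphenol | COc1cc(O)cc(OC)c1C | intermediate
4 | ethyl bromoacetate | CCOC(=O)CBr | starting material
5 | ethyl 2-(3,5-dimethoxy-4-methylphenoxy)acetate | CCOC(=O)COc1cc(OC)c(C)c(OC)c1 | intermediate
6 | 2-(3,5-dimethoxy-4-methylphenoxy)acetic acid | COc1cc(OCC(=O)O)cc(OC)c1C | intermediate
7 | tetrahydrofuran | C1CCOC1 | starting material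
8 | chlorotriisopropylsilane (triisopropylsilyl chloride) | CC(C)[Si](Cl)(C(C)C)C(C)C | starting material
9 | lithium ethenolate (lithium enolate of acetaldehyde) | C=C[O-].[Li+] | intermediate
10 | (ethenyloxy)triisopropylsilane | C=CO[Si](C(C)C)(C(C)C)C(C)C | intermediate
11 | (1,2-dibromoethoxy)triisopropylsilane (racemic) | BrCC(Br)O[Si](C(C)C)(C(C)C)C(C)C | intermediate
12 | [(2-bromoethenyl)oxy]triisopropylsilane (E/Z mixture, both isomers serve) | BrC=CO[Si](C(C)C)(C(C)C)C(C)C | intermediate
13 | lithium 2-(triisopropylsilyloxy)ethynide | [Li+].[C-]#CO[Si](C(C)C)(C(C)C)C(C)C | intermediate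
14 | (ethynyloxy)triisopropylsilane | C#CO[Si](C(C)C)(C(C)C)C(C)C | intermediate
15 | 2-(3,5-dimethoxy-4-methylphenoxy)acetyl chloride | COc1cc(OCC(Cl)=O)cc(OC)c1C | intermediate
16 | 2-(3,5-dimethoxy-4-methylphenoxy)ethen-1-one (aryloxyketene) | COc1cc(OC=C=O)cc(OC)c1C | intermediate
17 | 4-(3,5-dimethoxy-4-methylphenoxy)-3-(triisopropylsilyloxy)cyclobut-2-en-1-one (racemic) | COc1cc(OC2C(=O)C=C2O[Si](C(C)C)(C(C)C)C(C)C)cc(OC)c1C | intermediate
18 | 2-chloro-1,1-dimethoxyethane (chloroacetaldehyde dimethyl acetal) | COC(CCl)OC | starting material
19 | sodium 2-methoxyethynide | [Na+].[C-]#COC | intermediate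
20 | 1-methoxyprop-1-yne | CC#COC | intermediate
21 | (Z)-4-(3,5-dimethoxy-4-methylphenoxy)-3-(triisopropylsilyloxy)buta-1,3-dien-1-one | O=C=C/C(O[Si](C(C)C)(C(C)C)C(C)C)=C/Oc1cc(OC)c(C)c(OC)c1 | intermediate
22 | 4-[(Z)-2-(3,5-dimethoxy-4-methylphenoxy)-1-(triisopropylsilyloxy)ethenyl]-3-methoxy-2-methylcyclobut-2-en-1-one (racemic) | O=C1C(C)=C(OC)C1/C(O[Si](C(C)C)(C(C)C)C(C)C)=C/Oc1cc(OC)c(C)c(OC)c1 | intermediate
23 | (3E,5Z)-6-(3,5-dimethoxy-4-methylphenoxy)-3-methoxy-2-methyl-5-(triisopropylsilyloxy)hexa-1,3,5-trien-1-one | O=C=C(C)/C(OC)=C\C(O[Si](C(C)C)(C(C)C)C(C)C)=C\Oc1cc(OC)c(C)c(OC)c1 | intermediate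
24 | 6-(3,5-dimethoxy-4-methylphenoxy)-3-methoxy-2-methyl-5-(triisopropylsilyloxy)cyclohexa-2,4-dien-1-one (racemic) | O=C1C(C)=C(OC)C=C(O[Si](C(C)C)(C(C)C)C(C)C)C1Oc1cc(OC)c(C)c(OC)c1 | intermediate
25 | 2-(3,5-dimethoxy-4-methylphenoxy)-5-methoxy-6-methyl-3-(triisopropylsilyloxy)phenol | COc1cc(Oc2c(O)c(C)c(OC)cc2O[Si](C(C)C)(C(C)C)C(C)C)cc(OC)c1C | intermediate
26 | 2-(3,5-dimethoxy-4-methylphenoxy)-5-methoxy-4-methylbenzene-1,3-diol | COc1cc(Oc2c(O)c(C)c(OC)cc2O)cc(OC)c1C | intermediate
27 | 4-acetyl-2-(2-acetyl-3,5-dimethoxy-4-methylphenoxy)-3-hydroxy-5-methoxy-6-methylphenyl acetate | COc1cc(Oc2c(OC(C)=O)c(C)c(OC)c(C(C)=O)c2O)c(C(C)=O)c(OC)c1C | intermediate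
28 | 1-[3-(2-acetyl-3,5-dimethoxy-4-methylphenoxy)-2,4-dihydroxy-6-methoxy-5-methylphenyl]ethan-1-one (leprolomin 2-O-methyl ether) | COc1cc(Oc2c(O)c(C)c(OC)c(C(C)=O)c2O)c(C(C)=O)c(OC)c1C | intermediate
29 | leprolomin, 1-[3-(2-acetyl-3-hydroxy-5-methoxy-4-methylphenoxy)-2,4-dihydroxy-6-methoxy-5-methylphenyl]ethan-1-one | COc1cc(Oc2c(O)c(C)c(OC)c(C(C)=O)c2O)c(C(C)=O)c(O)c1C | target

## Step count and least certain steps

Total: 11 steps. Longest linear sequence: 8 steps (steps 3, 4, 5, 6, 8, 9, 10, 11, from tetrahydrofuran). The ring A arm (steps 1, 2) and the alkyne arm (step 7) join at steps 6 and 8.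

Step 8 (key step). The most likely failure is slow capture of the donor-substituted vinylketene 21 by the internal alkyne 20. The vinylketene would then be lost to acylation of the product phenol or to self-condensation, and some material could leak through the [4+2] orientation. The fallback swaps the roles of the two ynol ethers; it sets out from acid 6 and comes back at 26. Ketene 16, generated as in step 6, would be trapped with triisopropyl(prop-1-yn-1-yloxy)silane F1, made from commercial 1-propynyllithium by oxidation with LiOOt-Bu and O-silylation with TIPSOTf. This gives 4-(3,5-dimethoxy-4-methylphenoxy)-2-methyl-3-(triisopropylsilyloxy)cyclobut-2-en-1-one F2, which already carries the C3' methyl. Heating F2 with the terminal and less hindered methoxyethyne F3 (acetylide 19 protonated instead of methylated) would form C5'–C6', C3'–C4' and C1'–C6' and give 2-(3,5-dimethoxy-4-methylphenoxy)-5-methoxy-4-methyl-3-(triisopropylsilyloxy)phenol F4. Desilylation as in step 9 gives 26.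

Step 6. The acid-sensitive silyl ynol ether 14 may be protonated by the ammonium salt or acylated by 15 faster than the ketene captures it, and the vinylogous silyl ester 17 may lose its silyl group by hydrolysis on isolation. The fallback uses an alkyl ynol ether; it sets out from acid 6 and comes back at 26. Propan-2-ol, KH and trichloroethene would give 1,2-dichloro-1-(propan-2-yloxy)ethene F5, and n-BuLi followed by a proton quench 2-(ethynyloxy)propane F6. Ketene 16 adds F6 to give 4-(3,5-dimethoxy-4-methylphenoxy)-3-(propan-2-yloxy)cyclobut-2-en-1-one F7, a vinylogous ester that tolerates chromatography. Benzannulation of F7 with 20 as in step 8 gives 2-(3,5-dimethoxy-4-methylphenoxy)-5-methoxy-6-methyl-3-(propan-2-yloxy)phenol F8. BCl3 at 0 °C removes the secondary alkyl ether but not methyl ethers that lack an ortho carbonyl, and gives 26.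

Step 4. Bromide may attack silicon in the bromo-oxocarbenium intermediate, with loss of the silyl group instead of the proton. The fallback introduces silicon after the halogen; it sets out from acetal 18 and comes back at 14. Acetal exchange of 18 with formic acid and distillation gives chloroacetaldehyde F9. Enol silylation with TIPSOTf and Et3N gives [(2-chloroethenyl)oxy]triisopropylsilane F10, and LiN(i-Pr)2 as in step 5 gives 14.

Step 10. Ring A may take a second acetyl group at its other free position, or stay unacetylated if the reagent is held short, so that mixtures result. The fallback is a Houben–Hoesch acylation; it sets out from 26 and comes back at 28. MeCN, ZnCl2 and HCl gas in Et2O at 0 °C would give the bis(ketimine) dihydrochloride F11, each ring being switched off by its own iminium group as soon as it has reacted. Hydrolysis in hot water gives 28.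

Step 11. The C4' methyl group of ring B may be lost along with the C2 methyl of ring A if the chelate at ring B does not shield it enough. The fallback removes the ring A methyl before ring B carries a carbonyl; it sets out from 26 and comes back at 29. NBS at −78 °C brominates the most electron-rich position, C5', to give 4-bromo-2-(3,5-dimethoxy-4-methylphenoxy)-5-methoxy-6-methylbenzene-1,3-diol F12. Acetylation of ring A with Ac2O and BF3·OEt2, with acidic methanolysis of the phenol esters formed alongside, gives 1-[2-(3-bromo-2,6-dihydroxy-4-methoxy-5-methylphenoxy)-4,6-dimethoxy-5-methylphenyl]ethan-1-one F13. BCl3 then cleaves only the C2 methoxy and gives 1-[6-(3-bromo-2,6-dihydroxy-4-methoxy-5-methylphenoxy)-2-hydroxy-4-methoxy-3-methylphenyl]ethan-1-one F14. Hydrogenolysis of the C–Br bond (H2, Pd/C, Et3N) gives 1-[6-(2,6-dihydroxy-4-methoxy-3-methylphenoxy)-2-hydroxy-4-methoxy-3-methylphenyl]ethan-1-one F15. Acetylation of ring B at C5' with AcOH and BF3·OEt2, ring A now being deactivated by its acetyl, gives 29.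

## Further compounds

F1 | step 8 | triisopropyl(prop-1-yn-1-yloxy)silane | CC#CO[Si](C(C)C)(C(C)C)C(C)C
F2 | step 8 | 4-(3,5-dimethoxy-4-methylphenoxy)-2-methyl-3-(triisopropylsilyloxy)cyclobut-2-en-1-one (racemic) | COc1cc(OC2C(=O)C(C)=C2O[Si](C(C)C)(C(C)C)C(C)C)cc(OC)c1C
F3 | step 8 | methoxyethyne | COC#C
F4 | step 8 | 2-(3,5-dimethoxy-4-methylphenoxy)-5-methoxy-4-methyl-3-(triisopropylsilyloxy)phenol | COc1cc(Oc2c(O)cc(OC)c(C)c2O[Si](C(C)C)(C(C)C)C(C)C)cc(OC)c1C
F5 | step 6 | 1,2-dichloro-1-(propan-2-yloxy)ethene | CC(C)OC(Cl)=CCl
F6 | step 6 | 2-(ethynyloxy)propane | CC(C)OC#C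
F7 | step 6 | 4-(3,5-dimethoxy-4-methylphenoxy)-3-(propan-2-yloxy)cyclobut-2-en-1-one (racemic) | COc1cc(OC2C(=O)C=C2OC(C)C)cc(OC)c1C
F8 | step 6 | 2-(3,5-dimethoxy-4-methylphenoxy)-5-methoxy-6-methyl-3-(propan-2-yloxy)phenol | COc1cc(Oc2c(O)c(C)c(OC)cc2OC(C)C)cc(OC)c1C
F9 | step 4 | chloroacetaldehyde | ClCC=O
F10 | step 4 | [(2-chloroethenyl)oxy]triisopropylsilane (E/Z mixture) | ClC=CO[Si](C(C)C)(C(C)C)C(C)C
F11 | step 10 | 1-[3-(2-ethanimidoyl-3,5-dimethoxy-4-methylphenoxy)-2,4-dihydroxy-6-methoxy-5-methylphenyl]ethan-1-imine dihydrochloride | COc1cc(Oc2c(O)c(C)c(OC)c(C(C)=N)c2O)c(C(C)=N)c(OC)c1C.Cl.Cl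
F12 | step 11 | 4-bromo-2-(3,5-dimethoxy-4-methylphenoxy)-5-methoxy-6-methylbenzene-1,3-diol | COc1cc(Oc2c(O)c(C)c(OC)c(Br)c2O)cc(OC)c1C
F13 | step 11 | 1-[2-(3-bromo-2,6-dihydroxy-4-methoxy-5-methylphenoxy)-4,6-dimethoxy-5-methylphenyl]ethan-1-one | COc1cc(Oc2c(O)c(C)c(OC)c(Br)c2O)c(C(C)=O)c(OC)c1C
F14 | step 11 | 1-[6-(3-bromo-2,6-dihydroxy-4-methoxy-5-methylphenoxy)-2-hydroxy-4-methoxy-3-methylphenyl]ethan-1-one | COc1cc(Oc2c(O)c(C)c(OC)c(Br)c2O)c(C(C)=O)c(O)c1C
F15 | step 11 | 1-[6-(2,6-dihydroxy-4-methoxy-3-methylphenoxy)-2-hydroxy-4-methoxy-3-methylphenyl]ethan-1-one | COc1cc(Oc2c(O)c(C)c(OC)cc2O)c(C(C)=O)c(O)c1C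
A1 | alternative 1 | tri-O-benzyl leprolomin | COc1cc(Oc2c(OCc3ccccc3)c(C)c(OC)c(C(C)=O)c2OCc2ccccc2)c(C(C)=O)c(OCc2ccccc2)c1C
A2 | alternative 1 | 3-(benzyloxy)-5-methoxy-4-methyl-2-(trimethylsilyl)phenyl trifluoromethanesulfonate | COc1cc(OS(=O)(=O)C(F)(F)F)c([Si](C)(C)C)c(OCc2ccccc2)c1C
A3 | alternative 1 | 3-acetyl-2,6-bis(benzyloxy)-4-methoxy-5-methylphenyl acetate | CC(=O)Oc1c(OCc2ccccc2)c(C)c(OC)c(C(C)=O)c1OCc1ccccc1
A4 | alternative 2 | 1-[2,4-bis(benzyloxy)-3-[3-hydroxy-4-methyl-5-(triisopropylsilyloxy)phenoxy]-6-methoxy-5-methylphenyl]ethan-1-one | Cc1c(O)cc(Oc2c(OCc3ccccc3)c(C)c(OC)c(C(C)=O)c2OCc2ccccc2)cc1O[Si](C(C)C)(C(C)C)C(C)C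
A5 | alternative 2 | 4-methyl-3-(triisopropylsilyloxy)cyclobut-2-en-1-one (racemic) | CC1C(=O)C=C1O[Si](C(C)C)(C(C)C)C(C)C
A6 | alternative 2 | 1-[2,4-bis(benzyloxy)-3-(ethynyloxy)-6-methoxy-5-methylphenyl]ethan-1-one | C#COc1c(OCc2ccccc2)c(C)c(OC)c(C(C)=O)c1OCc1ccccc1
A7 | alternative 3 | leprolomin ring A 2-O-benzyl ether | COc1cc(Oc2c(O)c(C)c(OC)c(C(C)=O)c2O)c(C(C)=O)c(OCc2ccccc2)c1C
A8 | alternative 3 | 2-(2-acetyl-3-benzyloxy-5-methoxy-4-methylphenoxy)-1-methoxy-1,3-bis(trimethylsilyloxy)penta-1,3-diene | CC=C(O[Si](C)(C)C)C(Oc1cc(OC)c(C)c(OCc2ccccc2)c1C(C)=O)=C(OC)O[Si](C)(C)C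
A9 | alternative 3 | 4-methoxybut-3-yn-2-one | COC#CC(C)=O
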